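**Plan**

- Cut 1 is the CH(CH3)–CH2 bond on the ring side of the trans CH=CH unit, read as an allylic transposition: a ring-ethyl Grignard reagent plus a C20 secondary allylic ester. Cut 2 is the carbinol C–quaternary C bond of that ester (crotonaldehyde plus a C16 allyltrichlorosilane). Cut 3 is the C10–CH3 bond of the C16 chain (SN2' methylation of a farnesol-derived allylic chloride). Cut 4 is the ring C1–CH2 bond (Johnson–Claisen).
- Forward: farnesol is taken to the C20 ester in nine steps; (R)-3-methylcyclohexanone is taken to the ring bromide in eight steps (the six-membered ring is bought, not closed); the C20 and C12 halves are joined last.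
- Enabling feature: the trans-disubstituted C=C sits between the quaternary C(CH3)(CH=CH2) carbon and the CH(CH3) carbon. Shifted by one atom it is a secondary allylic ester whose fully substituted neighbour blocks α-attack, so a copper nucleophile must enter at the γ-carbon.
- Stereochemistry: ring C3 comes from the chiral pool and relays to ring C1 in the Claisen step. Chain C10 is set by a ligand-controlled copper SN2' reaction. The quaternary carbon and the carbinol carbon are set together in one catalysed allylation. The carbinol centre is then traded for the CH(CH3) centre by syn 1,3-chirality transfer, which also fixes the E-alkene.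

Key step: step 18

Remark: the senses of induction in steps 4 and 8 are assigned by analogy with the closest reported substrates; both ligands are available in either form, so the antipode is used if a model reaction shows the opposite sense.

**Chain half**

Step 1
Reactants: 1 (2E,6E)-farnesol
Product: 2 farnesyl TBS ether (tert-butyldimethyl{[(2E,6E)-3,7,11-trimethyldodeca-2,6,10-trien-1-yl]oxy}silane)
Conditions: TBSCl, imidazole, CH2Cl2, 0 °C to rt
Reagents that add atoms: tert-butyldimethylsilyl chloride, CC(C)(C)[Si](C)(C)Cl
Why: Routine silylation of a primary allylic alcohol gives an ether that should survive the Grignard step to come.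

Step 2
Reactants: 2 farnesyl TBS ether
Product: 3 (2E,6E,10E)-12-[(tert-butyldimethylsilyl)oxy]-2,6,10-trimethyldodeca-2,6,10-trien-1-ol
Conditions: SeO2 (0.1 equiv), t-BuOOH (3 equiv), salicylic acid (0.1 equiv), CH2Cl2, 0 °C to rt
Reagents that add atoms: tert-butyl hydroperoxide, CC(C)(C)OO (oxygen relayed through catalytic selenium dioxide, O=[Se]=O)
Why: Riley allylic oxidation (ene reaction then [2,3]-shift) should attack the terminal trisubstituted alkene at the methyl trans to the chain, giving the (E)-allylic alcohol.

Step 3
Reactants: 3 terminal allylic alcohol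
Product: 4 tert-butyl{[(2E,6E,10E)-12-chloro-3,7,11-trimethyldodeca-2,6,10-trien-1-yl]oxy}dimethylsilane
Conditions: N-chlorosuccinimide, Me2S, CH2Cl2, −40 to 0 °C
Reagents that add atoms: N-chlorosuccinimide, O=C1CCC(=O)N1Cl
Why: Corey–Kim chlorination should replace the primary allylic hydroxyl by chloride through SN2 attack on the alkoxysulfonium ion, without allylic shift or loss of the silyl ether.

Step 4
Reactants: 4 terminal allylic chloride
Product: 5 tert-butyldimethyl{[(2E,6E,10R)-3,7,10,11-tetramethyldodeca-2,6,11-trien-1-yl]oxy}silane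
Conditions: MeMgBr (1.2 equiv, slow addition), Cu(O2CC4H3S) (copper thiophene-2-carboxylate, 3 mol %), chiral phosphoramidite ligand (2,2'-biphenol backbone, N,N-bis[1-(2-methoxyphenyl)ethyl]amine; 3.3 mol %), CH2Cl2, −78 °C
Reagents that add atoms: methylmagnesium bromide, C[Mg]Br
Why: Copper-catalysed asymmetric allylic alkylation (SN2') of a 2-methyl-substituted primary allylic chloride with a Grignard reagent should deliver methyl to the γ-carbon, creating the isopropenyl group and the C10 stereocentre under control of the chiral ligand.

Step 5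
Reactants: 5 methylated silyl ether
Product: 6 (2E,6E,10R)-3,7,10,11-tetramethyldodeca-2,6,11-trien-1-ol
Conditions: Bu4NF (TBAF), THF, 0 °C to rt
Reagents that add atoms: none
Why: Fluoride-induced desilylation should free the primary allylic alcohol without touching the alkenes or the C10 centre.

Step 6
Reactants: 6 C16 allylic alcohol
Product: 7 (2E,6E,10R)-1-chloro-3,7,10,11-tetramethyldodeca-2,6,11-triene
Conditions: N-chlorosuccinimide, Me2S, CH2Cl2, −40 to 0 °C
Reagents that add atoms: N-chlorosuccinimide, O=C1CCC(=O)N1Cl
Why: Corey–Kim chlorination should give the primary allylic chloride with the (2E) geometry retained.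

Step 7
Reactants: 7 C16 allylic chloride
Product: 8 trichloro[(2E,6E,10R)-3,7,10,11-tetramethyldodeca-2,6,11-trien-1-yl]silane
Conditions: HSiCl3, CuCl (5 mol %), iPr2NEt, Et2O, 0 °C to rt; filtration and bulb-to-bulb distillation under argon
Reagents that add atoms: trichlorosilane, Cl[SiH](Cl)Cl
Why: Copper-catalysed silylation of primary allylic chlorides with HSiCl3 and a tertiary amine is an SN2 process that should give the linear allyltrichlorosilane with the E geometry intact.

Step 8
Reactants: 8 C16 allyltrichlorosilane; 9 (E)-but-2-enal (crotonaldehyde)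
Product: 11 (2E,4R,5S,8E,12R)-5-ethenyl-5,9,12,13-tetramethyltetradeca-2,8,13-trien-4-ol, via trichlorosilyl ether 10 (not isolated)
Conditions: (R,R)-bisphosphoramide catalyst (two 2,2'-bipyrrolidine-derived cyclic phosphoric triamide units joined through N,N'-dimethylpentane-1,5-diamine; 10 mol %), iPr2NEt, CH2Cl2, −78 °C; then aq. NaHCO3
Reagents that add atoms: none
Why: Lewis-base-catalysed allylation of a conjugated aldehyde with a γ,γ-disubstituted allyltrichlorosilane runs through a closed chair transition state at hexacoordinate silicon, so the E-substituent (the chain) should end anti to the new hydroxyl (relative configuration of the quaternary and carbinol centres), while the chiral bisphosphoramide should select the Si face of the aldehyde (absolute configuration).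

Step 9
Reactants: 11 C20 allylic alcohol
Product: 12 (2E,4R,5S,8E,12R)-5-ethenyl-5,9,12,13-tetramethyltetradeca-2,8,13-trien-4-yl 2-(diphenylphosphanyl)benzoate
Conditions: 2-(diphenylphosphanyl)benzoic acid, DCC, DMAP (cat.), CH2Cl2, rt, under argon
Reagents that add atoms: 2-(diphenylphosphanyl)benzoic acid, OC(=O)c1ccccc1P(c1ccccc1)c1ccccc1
Why: Steglich esterification should install the benzoate that serves both as leaving group and as phosphine directing group, with no change at the stereocentres.

**Ring half**

Step 10
Reactants: 13 (R)-3-methylcyclohexanone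
Product: 14 (2Z,5R)-2-(hydroxymethylidene)-5-methylcyclohexan-1-one
Conditions: HCO2Et (3 equiv), NaH (2 equiv), EtOH (cat.), Et2O, 0 °C to rt; then 1 M HCl
Reagents that add atoms: ethyl formate, CCOC=O
Why: Claisen condensation with ethyl formate should formylate the less hindered α-methylene (C6), remote from the methyl-bearing carbon, which is not enolisable and keeps its configuration.

Step 11
Reactants: 14 hydroxymethylene ketone
Product: 15 (2E,5R)-2-[(butylsulfanyl)methylidene]-5-methylcyclohexan-1-one
Conditions: n-BuSH (1.2 equiv), TsOH·H2O (cat.), benzene, reflux, Dean–Stark trap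
Reagents that add atoms: butane-1-thiol, CCCCS
Why: Acid-catalysed condensation of a hydroxymethylene ketone with a thiol should give the vinylogous thioester, which blocks this α-position and carries the carbon that later becomes the ring methylene.

Step 12
Reactants: 15 butylthiomethylene ketone
Product: 17 (3R,6E)-6-[(butylsulfanyl)methylidene]-2,2,3-trimethylcyclohexan-1-one, via monomethyl ketone 16 (not isolated)
Conditions: KOtBu (3 equiv), MeI (6 equiv), t-BuOH–THF, 0 °C to rt
Reagents that add atoms: iodomethane, CI
Why: With the other α-position blocked, enolisation is possible only toward the CH2 between the carbonyl and the CH(CH3) carbon, so exhaustive enolate methylation should build the gem-dimethyl carbon next to the untouched stereocentre.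

Step 13
Reactants: 17 dimethylated ketone
Product: 19 (4R)-3,3,4-trimethylcyclohex-1-ene-1-carbaldehyde, via allylic alcohol 18 (not isolated)
Conditions: LiAlH4, Et2O, 0 °C; then 1 M aq. HCl, THF, rt
Reagents that add atoms: water, O
Why: Hydride 1,2-reduction followed by acid-promoted ionisation of the allylic alcohol to a sulfur-stabilised allyl cation and hydrolysis (1,3-carbonyl transposition of an α-alkylthiomethylene ketone) should give the enal with the double bond toward the gem-dimethyl carbon.

Step 14
Reactants: 19 enal
Product: 20 [(4R)-3,3,4-trimethylcyclohex-1-en-1-yl]methanol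
Conditions: NaBH4, CeCl3·7H2O, MeOH, 0 °C
Reagents that add atoms: none
Why: Luche reduction should give clean 1,2-reduction of the enal to the primary allylic alcohol.

Step 15
Reactants: 20 cyclohexenylmethanol
Product: 22 ethyl [(1R,3R)-2,2,3-trimethyl-6-methylidenecyclohexyl]acetate, via ketene acetal 21 (not isolated)
Conditions: CH3C(OEt)3 (excess), EtCO2H (cat.), 140 °C, EtOH distilled off
Reagents that add atoms: triethyl orthoacetate, CCOC(C)(OCC)OCC
Why: Johnson–Claisen rearrangement forms the ring C1–CH2 bond and the exocyclic methylene in one [3,3] shift; the new bond should form axially on the face anti to the pseudoaxial methyl of the neighbouring C(CH3)2, which lies cis to the equatorial C3 methyl, so that C1 is set trans to C3 by relay from the chiral-pool centre.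

Step 16
Reactants: 22 ethyl ester
Product: 23 2-[(1R,3R)-2,2,3-trimethyl-6-methylidenecyclohexyl]ethan-1-ol
Conditions: LiAlH4, Et2O, 0 °C; aq. NaOH work-up
Reagents that add atoms: none
Why: Hydride reduction of the ester should give the primary alcohol; C1 is no longer α to a carbonyl, so it cannot epimerise.

Step 17
Reactants: 23 ring alcohol
Product: 24 (1R,3R)-1-(2-bromoethyl)-2,2,3-trimethyl-6-methylidenecyclohexane
Conditions: CBr4, PPh3, CH2Cl2, 0 °C
Reagents that add atoms: tetrabromomethane, BrC(Br)(Br)Br
Why: Appel bromination should convert the primary alcohol into the bromide under neutral conditions that leave the exocyclic alkene in place.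

**Union**

Step 18
Reactants: 24 ring bromide; 12 C20 allylic 2-(diphenylphosphanyl)benzoate
Product: 26 target (1R,3R)-1-[(3S,4E,6S,9E,13R)-6-ethenyl-3,6,10,13,14-pentamethylpentadeca-4,9,14-trien-1-yl]-2,2,3-trimethyl-6-methylidenecyclohexane, via Grignard reagent 25 (not isolated)
Conditions: 24, Mg turnings, Et2O, reflux; the solution of 25 added over 1 h to 12 and CuBr·SMe2 (50 mol %) in Et2O, rt, under argon; aq. NH4Cl
Reagents that add atoms: none
Why: The Grignard reagent and CuBr·SMe2 form an organocopper species that is bound by the ortho-phosphine of the benzoate and delivered within this chelate to the γ-carbon (the propenyl CH that bears the methyl) on the face syn to the C–O bond, giving a σ-allyl trivalent copper intermediate that collapses by reductive elimination with loss of the carboxylate. The closest known reaction type is the ortho-(diphenylphosphanyl)benzoate-directed copper-mediated allylic substitution of secondary allylic esters with Grignard reagents, which runs syn-SN2' with 1,3-chirality transfer. No ring is closed. The new CH(CH3) stereocentre is controlled by the (4R) carbinol centre: reaction through the conformer in which C4–H eclipses the alkene (allylic 1,3-strain keeps the quaternary carbon out of the alkene plane) together with syn delivery should give the (S) centre and the E-alkene at once, while the carbinol centre is consumed. The step needs γ over α regioselectivity and syn over anti facial selectivity: the fully substituted C5 next to the leaving group shuts down α-attack, and the phosphine tether, which leaves with the carboxylate, enforces the syn path and should outrun undirected addition to the ester carbonyl when the Grignard reagent is added slowly.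

**Compound list**

1 | (2E,6E)-farnesol | CC(C)=CCC/C(C)=C/CC/C(C)=C/CO | starting material
2 | farnesyl TBS ether | CC(C)=CCC/C(C)=C/CC/C(C)=C/CO[Si](C)(C)C(C)(C)C | intermediate
3 | (2E,6E,10E)-12-[(tert-butyldimethylsilyl)oxy]-2,6,10-trimethyldodeca-2,6,10-trien-1-ol | OC/C(C)=C/CC/C(C)=C/CC/C(C)=C/CO[Si](C)(C)C(C)(C)C | intermediate
4 | tert-butyl{[(2E,6E,10E)-12-chloro-3,7,11-trimethyldodeca-2,6,10-trien-1-yl]oxy}dimethylsilane | ClC/C(C)=C/CC/C(C)=C/CC/C(C)=C/CO[Si](C)(C)C(C)(C)C | intermediate
5 | tert-butyldimethyl{[(2E,6E,10R)-3,7,10,11-tetramethyldodeca-2,6,11-trien-1-yl]oxy}silane | CC(C)(C)[Si](C)(C)OC/C=C(\C)CC/C=C(\C)CC[C@@H](C)C(=C)C | intermediate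
6 | (2E,6E,10R)-3,7,10,11-tetramethyldodeca-2,6,11-trien-1-ol | OC/C=C(\C)CC/C=C(\C)CC[C@@H](C)C(=C)C | intermediate
7 | (2E,6E,10R)-1-chloro-3,7,10,11-tetramethyldodeca-2,6,11-triene | ClC/C=C(\C)CC/C=C(\C)CC[C@@H](C)C(=C)C | intermediate
8 | trichloro[(2E,6E,10R)-3,7,10,11-tetramethyldodeca-2,6,11-trien-1-yl]silane | Cl[Si](Cl)(Cl)C/C=C(\C)CC/C=C(\C)CC[C@@H](C)C(=C)C | intermediate
9 | (E)-but-2-enal (crotonaldehyde) | C/C=C/C=O | starting material
10 | trichlorosilyl ether of 11 | C=C[C@@](C)([C@H](O[Si](Cl)(Cl)Cl)/C=C/C)CC/C=C(\C)CC[C@@H](C)C(=C)C | intermediate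
11 | (2E,4R,5S,8E,12R)-5-ethenyl-5,9,12,13-tetramethyltetradeca-2,8,13-trien-4-ol | C=C[C@@](C)([C@H](O)/C=C/C)CC/C=C(\C)CC[C@@H](C)C(=C)C | intermediate
12 | (2E,4R,5S,8E,12R)-5-ethenyl-5,9,12,13-tetramethyltetradeca-2,8,13-trien-4-yl 2-(diphenylphosphanyl)benzoate | C=C[C@@](C)([C@H](OC(=O)c1ccccc1P(c1ccccc1)c1ccccc1)/C=C/C)CC/C=C(\C)CC[C@@H](C)C(=C)C | intermediate
13 | (R)-3-methylcyclohexanone | C[C@@H]1CCCC(=O)C1 | starting material
14 | (2Z,5R)-2-(hydroxymethylidene)-5-methylcyclohexan-1-one | C[C@@H]1CC/C(=C/O)C(=O)C1 | intermediate
15 | (2E,5R)-2-[(butylsulfanyl)methylidene]-5-methylcyclohexan-1-one | C[C@@H]1CC/C(=C\SCCCC)C(=O)C1 | intermediate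
16 | (3R,6E)-6-[(butylsulfanyl)methylidene]-2,3-dimethylcyclohexan-1-one (C2 epimers) | C[C@@H]1CC/C(=C\SCCCC)C(=O)C1C | intermediate
17 | (3R,6E)-6-[(butylsulfanyl)methylidene]-2,2,3-trimethylcyclohexan-1-one | C[C@@H]1CC/C(=C\SCCCC)C(=O)C1(C)C | intermediate
18 | (3R,6E)-6-[(butylsulfanyl)methylidene]-2,2,3-trimethylcyclohexan-1-ol (C1 epimers) | C[C@@H]1CC/C(=C\SCCCC)C(O)C1(C)C | intermediate
19 | (4R)-3,3,4-trimethylcyclohex-1-ene-1-carbaldehyde | C[C@@H]1CCC(C=O)=CC1(C)C | intermediate
20 | [(4R)-3,3,4-trimethylcyclohex-1-en-1-yl]methanol | C[C@@H]1CCC(CO)=CC1(C)C | intermediate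
21 | 1-ethoxyvinyl ether of 20 (mixed ketene acetal) | C[C@@H]1CCC(COC(=C)OCC)=CC1(C)C | intermediate
22 | ethyl [(1R,3R)-2,2,3-trimethyl-6-methylidenecyclohexyl]acetate | CCOC(=O)C[C@@H]1C(=C)CC[C@@H](C)C1(C)C | intermediate
23 | 2-[(1R,3R)-2,2,3-trimethyl-6-methylidenecyclohexyl]ethan-1-ol | OCC[C@@H]1C(=C)CC[C@@H](C)C1(C)C | intermediate
24 | (1R,3R)-1-(2-bromoethyl)-2,2,3-trimethyl-6-methylidenecyclohexane | BrCC[C@@H]1C(=C)CC[C@@H](C)C1(C)C | intermediate
25 | {2-[(1R,3R)-2,2,3-trimethyl-6-methylidenecyclohexyl]ethyl}magnesium bromide | Br[Mg]CC[C@@H]1C(=C)CC[C@@H](C)C1(C)C | intermediate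
26 | (1R,3R)-1-[(3S,4E,6S,9E,13R)-6-ethenyl-3,6,10,13,14-pentamethylpentadeca-4,9,14-trien-1-yl]-2,2,3-trimethyl-6-methylidenecyclohexane | C=C[C@@](C)(/C=C/[C@@H](C)CC[C@@H]1C(=C)CC[C@@H](C)C1(C)C)CC/C=C(\C)CC[C@@H](C)C(=C)C | target

**Step count and risks**

Total step count: 18. Longest linear sequence: 10 steps (steps 1 to 9, then step 18); the ring branch is 8 steps plus the union.

The three steps most likely to fail:

Step 18. The copper reagent may not be delivered through the phosphine chelate at a carbinol flanked by a quaternary carbon. The result would be attack on the ester carbonyl, incomplete chirality transfer, or loss of the Grignard reagent by homocoupling. The fallback replaces the organometallic substitution by a sigmatropic shift with the same syn sense of chirality transfer; it sets out from 11 and from Grignard reagent 25 (made from 24) and returns at 26. Carboxylation of 25 with CO2 (Et2O, −78 °C to rt, then HCl) should give 3-[(1R,3R)-2,2,3-trimethyl-6-methylidenecyclohexyl]propanoic acid F6. Esterification of F6 with 11 (DCC, DMAP, CH2Cl2) should give the allylic ester F7. Enolisation and silylation (LiN(iPr)2, Me3SiCl, Et3N, THF, −78 °C) should give the silyl ketene acetal F8, which on warming to rt should undergo Ireland–Claisen rearrangement through a chair transition state with the quaternary carbon equatorial to the rearranged trimethylsilyl ester F9, hydrolysed on aqueous work-up to the rearranged acid F10 (mixture at the α-carbon, which carries no stereocentre in the target). Coupling of F10 with 1-hydroxypyridine-2(1H)-thione (DCC, CH2Cl2, dark) should give the Barton ester F11, and its photolysis with t-BuSH (visible light, benzene, rt; Barton reductive decarboxylation) should give 26.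

Step 8. The Lewis-base-catalysed addition may be slow with an aliphatic enal, or may show poor facial selectivity, and the trichlorosilane may be lost to adventitious hydrolysis. The fallback changes the allyl donor from silicon to boron and the activation from Lewis base to Brønsted acid; it sets out from 7 and returns at 11. Borylation of 7 with bis(pinacolato)diboron (Pd2(dba)3 cat., DMSO, 50 °C) should give the linear (E)-allylboronate F4. Its addition to 9 under catalysis by the chiral phosphoric acid TRIP (3,3'-bis(2,4,6-triisopropylphenyl)-1,1'-binaphthyl-2,2'-diyl hydrogen phosphate, enantiomer chosen for Si-face attack; toluene, −30 °C) should proceed through the same chair arrangement to the pinacol borate ester F5, which is hydrolysed on work-up to 11.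

Step 4. Methyl may be transferred with poor γ/α regioselectivity or poor facial selectivity at a centre that is too remote from the others for later purification by diastereomer separation. The fallback sets the centre by reagent-controlled epoxidation and stereospecific opening instead; it sets out from 3 and returns at 5. Sharpless asymmetric epoxidation of 3 (Ti(OiPr)4, L-(+)-diethyl tartrate, t-BuOOH, 4 Å molecular sieves, CH2Cl2, −20 °C) should give the (2S,3S)-epoxy alcohol F1. Me2CuLi (Et2O, −20 °C) should open it with inversion at the secondary epoxide carbon, the other being fully substituted, to give the (2R,3R)-1,2-diol F2. 1,1'-Thiocarbonyldiimidazole (toluene, 80 °C) should give the cyclic thionocarbonate F3, and Corey–Winter elimination with P(OMe)3 (110 °C) should give the isopropenyl group of 5.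

**Further compounds**

F1 | step 4 | [(2S,3S)-3-{(3E,7E)-9-[(tert-butyldimethylsilyl)oxy]-3,7-dimethylnona-3,7-dien-1-yl}-2-methyloxiran-2-yl]methanol | CC(C)(C)[Si](C)(C)OC/C=C(\C)CC/C=C(\C)CC[C@@H]1O[C@@]1(C)CO
F2 | step 4 | (2R,3R,6E,10E)-12-[(tert-butyldimethylsilyl)oxy]-2,3,6,10-tetramethyldodeca-6,10-diene-1,2-diol | CC(C)(C)[Si](C)(C)OC/C=C(\C)CC/C=C(\C)CC[C@@H](C)[C@@](C)(O)CO
F3 | step 4 | cyclic thionocarbonate of F2 (1,3-dioxolane-2-thione) | CC(C)(C)[Si](C)(C)OC/C=C(\C)CC/C=C(\C)CC[C@@H](C)[C@]1(C)COC(=S)O1
F4 | step 8 | 4,4,5,5-tetramethyl-2-[(2E,6E,10R)-3,7,10,11-tetramethyldodeca-2,6,11-trien-1-yl]-1,3,2-dioxaborolane | CC1(C)OB(C/C=C(\C)CC/C=C(\C)CC[C@@H](C)C(=C)C)OC1(C)C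
F5 | step 8 | pinacol borate ester of 11 | C=C[C@@](C)([C@H](OB1OC(C)(C)C(C)(C)O1)/C=C/C)CC/C=C(\C)CC[C@@H](C)C(=C)C
F6 | step 18 | 3-[(1R,3R)-2,2,3-trimethyl-6-methylidenecyclohexyl]propanoic acid | OC(=O)CC[C@@H]1C(=C)CC[C@@H](C)C1(C)C
F7 | step 18 | ester of 11 with acid F6 | C=C[C@@](C)([C@H](OC(=O)CC[C@@H]1C(=C)CC[C@@H](C)C1(C)C)/C=C/C)CC/C=C(\C)CC[C@@H](C)C(=C)C
F8 | step 18 | trimethylsilyl ketene acetal of F7 | C=C[C@@](C)([C@H](OC(O[Si](C)(C)C)=CC[C@@H]1C(=C)CC[C@@H](C)C1(C)C)/C=C/C)CC/C=C(\C)CC[C@@H](C)C(=C)C
F9 | step 18 | rearranged trimethylsilyl ester (α-epimers) | C=C[C@@](C)(/C=C/[C@@H](C)C(C[C@@H]1C(=C)CC[C@@H](C)C1(C)C)C(=O)O[Si](C)(C)C)CC/C=C(\C)CC[C@@H](C)C(=C)C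
F10 | step 18 | rearranged acid, the 1-carboxy derivative of 26 at the CH2 next to the CH(CH3) centre (α-epimers) | C=C[C@@](C)(/C=C/[C@@H](C)C(C[C@@H]1C(=C)CC[C@@H](C)C1(C)C)C(=O)O)CC/C=C(\C)CC[C@@H](C)C(=C)C
F11 | step 18 | 2-thioxopyridin-1(2H)-yl ester of F10 (Barton ester) | C=C[C@@](C)(/C=C/[C@@H](C)C(C[C@@H]1C(=C)CC[C@@H](C)C1(C)C)C(=O)On1ccccc1=S)CC/C=C(\C)CC[C@@H](C)C(=C)C
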